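In a one-step world substrate meets reagent, target appears and stays, and one clock is enough to reckon with. For the delta flask that clock can be read from the epsilon run, which has the same charge.

| flask | substrate | reagent | free catalyst | time |
|---|---|---|---|---|
| epsilon | 300 mM | 450 mM | 6.00 mM |  |
| zeta | 300 mM | 900 mM | 6.00 mM |  |
| theta | 300 mM | 450 mM | 12.0 mM |  |
| gamma | 450 mM | 450 mM | 6.00 mM |  |
| delta | 300 mM | 450 mM | 6.00 mM | 19 h |

| run | time / h | [target] / mM |
|---|---|---|
| epsilon run | 0.53 | 38.0 |
| epsilon run | 1.1 | 70.8 |
| epsilon run | 1.6 | 92.0 |
| epsilon run | 2.1 | 109.2 |
| epsilon run | 2.7 | 125.2 |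
| epsilon run | 3.2 | 135.0 |
| zeta run | 0.53 | 42.6 |
| zeta run | 1.1 | 79.3 |
| zeta run | 1.6 | 101.8 |
| zeta run | 2.1 | 118.5 |
| zeta run | 2.7 | 135.8 |
| zeta run | 3.2 | 145.0 |
| theta run | 0.53 | 73.1 |
| theta run | 1.1 | 125.2 |
| theta run | 1.6 | 157.0 |
| theta run | 2.1 | 180.9 |
| theta run | 2.7 | 201.1 |
| theta run | 3.2 | 209.3 |
| gamma run | 0.53 | 50.3 |
| gamma run | 1.1 | 90.2 |
| gamma run | 1.6 | 117.9 |
| gamma run | 2.1 | 138.4 |
| gamma run | 2.7 | 158.2 |
| gamma run | 3.2 | 168.0 |

(standard deviation of a reading: 0.9 mM)

- Overall: substrate + reagent -> target, with free catalyst as catalyst.
- Constant volume, constant temperature.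
- An order is taken over about fifteen percent of the charge, up and down.

- apparent order in [substrate] of the starting rate, round the charge of the epsilon run (the rate where two percent of its substrate have turned into target) (one fixed amount of target, the same in the runs compared)
- apparent order in [free catalyst] of the starting rate, round the charge of the epsilon run (the rate where two percent of its substrate have turned into target)
- target in the delta run at 19 h, as a share of the substrate charged

In the epsilon run substrate is the limiting reagent, 300 mM against 450 mM of reagent, so in the one-step world the substrate charge is the ceiling for target. The first epsilon reading, 38.0 mM at 0.53 h, gives a mean early rate of 71.7 mM h⁻¹. The substrate charge divided by that rate is the charge time τ, here 4.18 h, a reading with its scatter. The bench rule then says that the converted share after a time t is 1 − exp(−t/τ), which puts the delta run at 98.9% by 19 h.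

The rule can be tried on the last epsilon reading. At 3.2 h it gives 160 mM, but the flask shows 135.0 mM, a ratio of 0.844, so the rule has already stopped working inside the readings. The time asked is also 5.94 times the time of that last reading.

So the first answer goes back in for a second round. The last two epsilon readings give a rate of 19.6 mM h⁻¹, a reading with its scatter. Taking the substrate left as charge minus target, a new charge time comes to 8.42 h, longer than the first. Run from the last reading to 19 h, and with target still assumed to stay, this reckoning of ours ends at 91.6%.

The forecast differs from this reckoning. It gives orders of 0.8 in substrate and 1.03 in free catalyst, and a lower 63% for the delta run. Its ground for the falling rate reads: “This points to time-based catalyst death rather than product inhibition.”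

The simulation gives 0.74 in substrate, 1.0 in free catalyst, and 43.1% for the delta run.

    free catalyst + substrate → loaded catalyst + by-product (65.16 M⁻¹ h⁻¹)
    loaded catalyst + reagent → target + free catalyst (117.4 M⁻¹ h⁻¹)
    target → decomposed product (0.05256 h⁻¹)
    free catalyst + substrate → spent catalyst + substrate (1.134 M⁻¹ h⁻¹)

With the conversion of target into decomposed product taken away, the delta run reaches 90.6% rather than 43.1%, so that conversion is the main reason for the low share. Counted as born at τ, target in the delta run ages 14.8 h, and 45.9% of it survives that age, which gives 41.6%. In the gamma run the first reading gives a charge time of 4.74 h, which puts a quarter of the substrate charged at 1.36 h, and target in the gamma run reaches that mark at 1.51 h.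

The runs were generated by integration for an exercise, and the scatter is random.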